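A percentage point here is a unit of substrate held: an idle adduct counts as two units, and each idle adduct also counts as one target in any amount of target.

- gamma: substrate 2.8 M; run made earlier
- flask: substrate 2.0 M; time 50 min

gamma run (percent of the substrate charged)

| time / min | target / % | isomer of the product / % | substrate / % |
|---|---|---|---|
| 3.00 | 6.5 | 3.2 | 76.4 |
| 6.00 | 11.2 | 5.3 | 60.4 |
| 12.0 | 17.9 | 9.1 | 38.5 |
| 20.0 | 23.6 | 11.4 | 22.8 |
| 40.0 | 29.2 | 14.4 | 10.3 |

(standard deviation of a reading: 0.5 percentage points)

- percent here means substrate units held: one idle adduct or self-condensation product counts as two
- what is said of target includes idle adduct
- the earlier runs were read with a standard deviation of 0.5 percentage points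
- candidate steps: substrate <-> target; substrate <-> isomer of the product; substrate + target <-> idle adduct; 2 substrate -> self-condensation product; target -> over-reaction product
- in an amount of target, one idle adduct counts as one target

- ratio of target to isomer of the product at 25 s
- ratio of target to isomer of the product at 50 min
- which of target and isomer of the product there is more of at 50 min

If target and isomer of the product both come from substrate by first-order steps, each gain is its rate constant times the mean substrate over the time passed, times that time. Replacing the curve by its mean pays at once, since the same mean stands in both gains and falls out of their ratio. What remains is the split (selectivity factor), total target read over total isomer read in the gamma run, 2.04.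

The first objection is the charge: the flask holds 2.0 M against 2.8 M, and the steps to idle adduct and self-condensation product follow concentration, so its substrate curve differs. But a different curve changes the shared mean, which cancels, and idle adduct stays counted in target.

The second objection is stronger: return steps and over-reaction act on the products, where the mean does not cancel. Such a leak should show as drift. The first two readings give 2.08 and the last two 2.05, a difference of 0.0358, smaller than the 0.173 that isomer scatter lends the early ratio. No drift is readable up to 40.0 min, though 50 min lies beyond the last reading.

The third objection is the split's own scatter, about 0.0525. That leaves target ahead, and this reckoning commits to the split at both asked times.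

The forecast, a little lower, gives 2.03 at 25 s and 2 at 50 min, with target leading: "Both come from substrate by first-order steps, so the ratio is the rate-constant ratio".

The flask gives 1.91 at 25 s and 2.03 at 50 min, with target at 32.6% against isomer at 16.1%.

substrate ⇌ target (K = 7.27, k = 3.91 × 10⁻⁴ s⁻¹); substrate ⇌ isomer of the product (K = 3.10, k = 2.05 × 10⁻⁴ s⁻¹); substrate + target ⇌ idle adduct, settled at all times (K = 10.1 M⁻¹); 2 substrate → self-condensation product (k = 1.10 × 10⁻⁴ M⁻¹ s⁻¹); target → over-reaction product (k = 1.08 × 10⁻⁴ s⁻¹) The forward rates from substrate to target and isomer stand at 1.9 to one just after the start, and the loss of target to over-reaction product has turned over 1.73% of the charge by 50 min, while the split times the flask's isomer gives 32.8% of target. The neighbour charged with 0.50 M, a quarter of the flask's charge, reads 1.89 at 50 min with 3.81% over-reaction product, and there the split times its isomer of 20.3% gives 41.3% of target against 38.2% held.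

The runs stem from a simulated flask for an exercise; noise was put on by code.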